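**Retrosynthetic overview**

1. Numbering used throughout (elemane positions): ring C5–C10; C10 carries CH3 (C14) and the vinyl group C1=C2; C5 carries C4(=C3H2)–C15H2OH; C7 carries C11(=C13H2)–C12O2H; O6 is on C6 and the ester oxygen O8 on C8.
2. Enabling feature: the vinyl carbon C1 and the hydroxyl oxygen O15 sit cis on the neighbouring ring carbons C10 and C5 and are 1,6-related (C1–C10–C5–C4–C15–O15). They can therefore be tied into a temporary δ-lactone (ring O15–C15–C4–C5–C10–C1=O) whose enolate makes C10 a planar nucleophile.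
3. Key disconnection C9–C10: the lactone enolate opens a C8–C9 epoxide at C9. The epoxide is made in the same flask from a C8 tosylate and C9 alcohol, with inversion at C8. The cis ring fusion fixes quaternary C10 from either C10 epimer, and O8 is released free for the ester.
4. The C5–C8 stereotetrad comes from (S)-5-(hydroxymethyl)furan-2(5H)-one: trans cuprate addition (C7), trans enolate hydroxylation (C6), lactol Wittig, anti cuprate addition to the γ-silyloxy enoate (C5). Both 2-propenyl units come from 2-bromoallyl ethers.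
5. Ring order: γ-butyrolactone template (opened) → temporary δ-lactone → cyclohexane (key step, the only ring of the target) → δ-lactone opened by reduction and Wittig (vinyl + 15-OH). End game: O8 acylation, then C12 ether → enal → acid.

Key step: step 15

Remark: esters 20–21 and lactones 22–23 are expected as mixtures of C10 epimers and lactols 14 and 25 as anomer mixtures; no separation is planned because these centres are erased in steps 15, 10 and 17.

**Route**

Step 1
Reactants: 1 2,3-dibromoprop-1-ene; 2 (4-methoxyphenyl)methanol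
Product: 3 1-{[(2-bromoprop-2-en-1-yl)oxy]methyl}-4-methoxybenzene
Conditions: NaH, Bu4NI (cat.), THF, 0 °C → rt
Reagents that add atoms: none
Why: Williamson ether synthesis in which the alkoxide of 2 should displace only the allylic bromide of 1 (SN2), the vinylic C–Br bond being inert; no stereocentre is formed.

Step 2
Reactants: 4 2-bromoprop-2-en-1-ol
Product: 5 2-bromo-3-[(2-methoxypropan-2-yl)oxy]prop-1-ene
Conditions: 2-methoxyprop-1-ene, PPTS (cat.), CH2Cl2, 0 °C; Et3N
Reagents that add atoms: 2-methoxyprop-1-ene, C=C(C)OC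
Why: Acid-catalysed addition of the alcohol to the enol ether (mixed ketal formation) should give an achiral, base-stable protecting group that survives halogen–lithium exchange and is lost with trace acid; no stereocentre is formed.

Step 3
Reactants: 6 3-methylfuran-2(5H)-one
Product: 7 sodium (Z)-4-hydroxy-2-methylbut-2-enoate
Conditions: NaOH (1.0 equiv), H2O/THF, 0 °C → rt; lyophilise
Reagents that add atoms: sodium hydroxide, [Na+].[OH-]
Why: Lactone saponification should open the butenolide with the Z double bond dictated by the ring (carboxylate and CH2O cis), and the product is kept as its salt to prevent relactonisation.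

Step 4
Reactants: 7 sodium (Z)-4-hydroxy-2-methylbut-2-enoate
Product: 8 (Z)-4-acetoxy-2-methylbut-2-enoic acid
Conditions: NaH (1.0 equiv), DMF, 0 °C; Ac2O (1.05 equiv), −40 → 0 °C; then cold aq. HCl to pH 3
Reagents that add atoms: acetic anhydride, CC(=O)OC(C)=O
Why: O-Acetylation (nucleophilic acyl substitution) of the alkoxide, far more nucleophilic than the carboxylate in the dianion, should cap the hydroxyl without touching the Z alkene, so that acidification can no longer return the lactone.

Step 5
Reactants: 9 (S)-5-(hydroxymethyl)furan-2(5H)-one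
Product: 10 (S)-5-{[(tert-butyldimethylsilyl)oxy]methyl}furan-2(5H)-one
Conditions: TBSCl, imidazole, CH2Cl2, 0 °C → rt
Reagents that add atoms: tert-butyl(chloro)dimethylsilane, C[Si](C)(Cl)C(C)(C)C
Why: Standard silyl ether formation on the primary alcohol; the C8 stereocentre is untouched.

Step 6
Reactants: 10 (S)-5-{[(tert-butyldimethylsilyl)oxy]methyl}furan-2(5H)-one; 3 1-{[(2-bromoprop-2-en-1-yl)oxy]methyl}-4-methoxybenzene
Product: 11 (4R,5S)-5-{[(tert-butyldimethylsilyl)oxy]methyl}-4-{3-[(4-methoxybenzyl)oxy]prop-1-en-2-yl}dihydrofuran-2(3H)-one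
Conditions: 3 (2.2 equiv), t-BuLi (4.4 equiv), Et2O, −78 °C; CuI (1.1 equiv), −78 → −40 °C; then 10, −78 °C; aq. NH4Cl/NH3
Reagents that add atoms: none
Why: 1,4-Addition of the lithium dialkenylcuprate R2CuLi to the butenolide should deliver the alkenyl group to the ring face opposite the C8 silyloxymethyl group, setting C7 trans to it (substrate control).

Step 7
Reactants: 11 (4R,5S)-lactone
Product: 12 (3S,4S,5S)-5-{[(tert-butyldimethylsilyl)oxy]methyl}-3-hydroxy-4-{3-[(4-methoxybenzyl)oxy]prop-1-en-2-yl}dihydrofuran-2(3H)-one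
Conditions: KN(SiMe3)2, THF, −78 °C; 3-phenyl-2-(phenylsulfonyl)oxaziridine, −78 °C; AcOH
Reagents that add atoms: 3-phenyl-2-(phenylsulfonyl)oxaziridine, O=S(=O)(c1ccccc1)N1OC1c1ccccc1
Why: Enolate hydroxylation with an N-sulfonyloxaziridine (Davis oxidation) should occur on the enolate face opposite the adjacent C7 substituent, setting the C6 hydroxyl trans to it.

Step 8
Reactants: 12 (3S,4S,5S)-hydroxy lactone
Product: 13 (3S,4R,5S)-3-[(tert-butyldimethylsilyl)oxy]-5-{[(tert-butyldimethylsilyl)oxy]methyl}-4-{3-[(4-methoxybenzyl)oxy]prop-1-en-2-yl}dihydrofuran-2(3H)-one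
Conditions: TBSOTf, 2,6-lutidine, CH2Cl2, −78 → 0 °C
Reagents that add atoms: tert-butyldimethylsilyl trifluoromethanesulfonate, C[Si](C)(OS(=O)(=O)C(F)(F)F)C(C)(C)C
Why: Silylation of the hindered α-hydroxy lactone with the silyl triflate; no stereocentre changes.

Step 9
Reactants: 13 (3S,4R,5S)-bis-silyl lactone
Product: 14 the corresponding tetrahydrofuran-2-ol (lactol, anomer mixture; ring C3–C5 configured as in 13)
Conditions: iBu2AlH (1.2 equiv), CH2Cl2, −78 °C; aq. KNaC4H4O6 (potassium sodium tartrate)
Reagents that add atoms: none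
Why: Partial reduction of the γ-lactone stops at the aluminium hemiacetal at low temperature and exposes C5 as a masked aldehyde without epimerising C6.

Step 10
Reactants: 14 lactol; 15 ethyl (triphenyl-λ5-phosphanylidene)acetate
Product: 16 ethyl (E)-4,7-bis[(tert-butyldimethylsilyl)oxy]-6-hydroxy-5-{3-[(4-methoxybenzyl)oxy]prop-1-en-2-yl}hept-2-enoate (hept C4, C5, C6 = C6, C7, C8, configured as in 13)
Conditions: toluene, 80 °C
Reagents that add atoms: none
Why: Wittig olefination of the open hydroxy-aldehyde form of the lactol with the stabilised ylide should give the E enoate and free the C8 hydroxyl; no stereocentre is formed.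

Step 11
Reactants: 16 hydroxy enoate
Product: 17 ethyl (E)-4,7-bis[(tert-butyldimethylsilyl)oxy]-5-{3-[(4-methoxybenzyl)oxy]prop-1-en-2-yl}-6-(tosyloxy)hept-2-enoate
Conditions: TsCl, Et3N, DMAP (cat.), CH2Cl2, 0 °C → rt
Reagents that add atoms: 4-methylbenzenesulfonyl chloride, Cc1ccc(S(=O)(=O)Cl)cc1
Why: Sulfonylation of the only free hydroxyl turns O8 into a leaving group with retention at C8 and blocks oxa-Michael closure onto the enoate.

Step 12
Reactants: 17 tosyloxy enoate; 5 2-bromo-3-[(2-methoxypropan-2-yl)oxy]prop-1-ene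
Product: 19 ethyl 4,7-bis[(tert-butyldimethylsilyl)oxy]-3-{3-[(2-methoxypropan-2-yl)oxy]prop-1-en-2-yl}-5-{3-[(4-methoxybenzyl)oxy]prop-1-en-2-yl}-6-(tosyloxy)heptanoate (new centre hept C3 = C5, anti to the C6 silyloxy group), via silyl ketene acetal 18 (not isolated)
Conditions: 5 (3 equiv), t-BuLi (6 equiv), Et2O, −78 °C; CuI (1.5 equiv), −78 → −40 °C; then Me3SiCl/Et3N (5 equiv), 17, THF, −78 °C; aq. NH4Cl/NH3, rt
Reagents that add atoms: none
Why: Chlorosilane-accelerated 1,4-addition of the lithium dialkenylcuprate to the E γ-silyloxy enoate should follow the Felkin–Anh-type preference for attack anti to the γ-oxygen substituent, setting C5 anti to O6, while the enolate is trapped as 18 and cannot displace the tosylate.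

Step 13
Reactants: 19 conjugate adduct
Product: 20 ethyl 4,7-bis[(tert-butyldimethylsilyl)oxy]-3-{3-[(2-methoxypropan-2-yl)oxy]prop-1-en-2-yl}-5-{3-[(4-methoxybenzyl)oxy]prop-1-en-2-yl}-2-methyl-6-(tosyloxy)heptanoate (both epimers at hept C2 = C10)
Conditions: MeI (5 equiv), THF, −78 °C; LiN(iPr)2 (1.2 equiv) added slowly; AcOH
Reagents that add atoms: iodomethane, CI
Why: Ester enolate alkylation with in situ trapping installs C14 before the enolate can attack the tosylate, and the uncontrolled new C10 centre is harmless because it is planarised in step 15.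

Step 14
Reactants: 20 α-methyl ester
Product: 22 3-methyl-5-methylideneoxan-2-one carrying at C4 the 1-[(tert-butyldimethylsilyl)oxy]-4-hydroxy-2-{3-[(4-methoxybenzyl)oxy]prop-1-en-2-yl}-3-(tosyloxy)butyl chain (C5–C8 as set before; C10 epimers), via diol ester 21 (not isolated)
Conditions: CSA (0.1 equiv), MeOH/CH2Cl2, 0 °C; Et3N, concentrate; then PPTS (cat.), toluene, 60 °C
Reagents that add atoms: none
Why: Mild acid methanolysis removes the ketal and the primary silyl ether but not the hindered secondary one, and the freed C15 hydroxyl closes the six-membered lactone by acid-catalysed transesterification; no stereocentre changes.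

Step 15
Reactants: 22 hydroxy tosylate δ-lactone
Product: 24 cis-fused 5-[(tert-butyldimethylsilyl)oxy]-7-hydroxy-6-{3-[(4-methoxybenzyl)oxy]prop-1-en-2-yl}-8a-methyl-4-methylidene-3,4,4a,5,6,7,8,8a-octahydro-1H-isochromen-1-one (isochromene C8a, C4a, C5, C6, C7 = C10, C5, C6, C7, C8), via epoxy lactone 23 (not isolated)
Conditions: LiN(SiMe3)2 (1.05 equiv), THF, −78 → 0 °C; then KN(SiMe3)2 (1.3 equiv), −78 °C → rt; AcOH
Reagents that add atoms: none
Why: The first equivalent of base deprotonates the C9 hydroxyl, and the alkoxide displaces the adjacent C8 tosylate (3-exo-tet, inversion at C8) to give terminal epoxide 23; the second base then forms the planar potassium enolate of the δ-lactone, which erases the C10 epimer mixture, and C10 opens the epoxide at its primary carbon C9 by SN2. The closest known reaction type is the intramolecular epoxide opening by a stabilised carbanion (epoxynitrile-type cyclisation) and the intramolecular alkylation of lactone enolates. The cyclohexane, the only ring closed, forms in the 6-endo-tet mode with respect to the epoxide (enolexo with respect to the enolate) through a chair in which O8, the C7 substituent and O6 are equatorial. C10 is controlled by the temporary lactone ring: allylic 1,2-strain with the C10 methyl and allylic 1,3-strain with the exocyclic C4 methylene hold the C5 side chain pseudoaxial over one enolate face, so the C9–C10 bond can only form cis to it and the cis-fused bicycle (C1 and C4 cis, methyl trans to C4) results from either C10 epimer, while C8 keeps the configuration created by the inversion because the enolate attacks C9. The step needs attack at C9 instead of 5-exo attack at C8, secured by the primary versus branched secondary epoxide carbons and the fully substituted nucleophile, and it needs the epoxide to close before the enolate forms, secured by the staged base addition and the far higher kinetic acidity of the hydroxyl. Translactonisation of the new C8 alkoxide onto C1 is not expected because the bridged lactone would push the C6 silyl ether into the bicyclic cavity.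

Step 16
Reactants: 24 bicyclic lactone
Product: 25 the corresponding 1-hydroxy-isochromane (lactol, anomer mixture)
Conditions: iBu2AlH (2.5 equiv), CH2Cl2, −78 °C; aq. KNaC4H4O6
Reagents that add atoms: none
Why: Partial reduction of the δ-lactone to the lactol (stable aluminium hemiacetal at low temperature), the free C8 hydroxyl consuming one hydride equivalent; C10 is quaternary and cannot epimerise.

Step 17
Reactants: 25 lactol
Product: 26 6-O-TBS-12-O-(4-methoxybenzyl)-elema-1,3,11(13)-triene-6,8,12,15-tetrol with free 8-OH and 15-OH (ring configured as the target, vinyl on C10 cis to the C5 substituent)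
Conditions: Ph3PCH3Br, KOt-Bu, THF, 0 → 50 °C
Reagents that add atoms: methyltriphenylphosphonium bromide, C[P+](c1ccccc1)(c1ccccc1)c1ccccc1.[Br-]
Why: Wittig methylenation of the aldehyde form of the lactol converts C1 into the vinyl group and releases the C15 hydroxyl, removing the temporary ring; no stereocentre is affected.

Step 18
Reactants: 26 8,15-diol
Product: 27 the 15-O-TBS ether of 26 (8-OH free)
Conditions: TBSCl (1.1 equiv), imidazole, CH2Cl2, 0 °C
Reagents that add atoms: tert-butyl(chloro)dimethylsilane, C[Si](C)(Cl)C(C)(C)C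
Why: The primary allylic C15 hydroxyl should be silylated much faster than the hindered secondary C8 hydroxyl (steric differentiation in silyl ether formation).

Step 19
Reactants: 27 8-alcohol; 8 (Z)-4-acetoxy-2-methylbut-2-enoic acid
Product: 29 the 8-O-[(Z)-4-acetoxy-2-methylbut-2-enoyl] ester of 27, via mixed anhydride 28 (not isolated)
Conditions: 8, 2,4,6-Cl3C6H2COCl, Et3N, toluene, rt; then 27, DMAP, toluene, rt → 40 °C
Reagents that add atoms: none
Why: Yamaguchi esterification via mixed anhydride 28 should acylate the equatorial C8 hydroxyl at the less hindered carbonyl while preserving the Z geometry of the side chain; no stereocentre is formed.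

Step 20
Reactants: 29 fully protected ester
Product: 30 the 12-alcohol (4-methoxybenzyl group removed; 6-O-TBS, 15-O-TBS and both esters kept)
Conditions: DDQ, CH2Cl2/pH 7 buffer, 0 °C → rt
Reagents that add atoms: none
Why: Oxidative cleavage of the 4-methoxybenzyl ether by DDQ (hydride abstraction, then hydrolysis of the oxocarbenium ion) unveils only the C12 allylic alcohol, silyl ethers and esters being inert.

Step 21
Reactants: 30 12-alcohol
Product: 31 the 12-al (2-substituted acrolein on C7)
Conditions: MnO2 (excess), CH2Cl2, rt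
Reagents that add atoms: none
Why: MnO2 oxidises the primary allylic alcohol to the enal while O6 and O15 stay silylated, so that neither a lactol nor a lactone can form.

Step 22
Reactants: 31 bis-silyl enal
Product: 32 6,15-dihydroxy enal (expected to equilibrate with its C6–O–C12 lactol)
Conditions: HF·pyridine, pyridine, THF, 0 °C → rt
Reagents that add atoms: none
Why: Fluoride-mediated cleavage of both silyl ethers is done at the aldehyde stage, where the product cannot lactonise as a free acid could under these conditions.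

Step 23
Reactants: 32 dihydroxy enal
Product: 33 target, 8-O-[(Z)-4-acetoxy-2-methylbut-2-enoyl]-6,15-dihydroxyelema-1,3,11(13)-trien-12-oic acid with the configuration of the given structure
Conditions: NaClO2, NaH2PO4, 2-methylbut-2-ene, t-BuOH/H2O, 0 °C
Reagents that add atoms: sodium chlorite, [Na+].[O-]Cl=O
Why: Pinnick oxidation converts the enal (open form of the lactol equilibrium) into the acrylic acid under buffered conditions, without oxidising the free hydroxyls or the alkenes (2-methylbut-2-ene scavenges HOCl) and mildly enough to avoid lactonisation onto O6.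

**Compound list**

1 | 2,3-dibromoprop-1-ene | C=C(Br)CBr | starting material
2 | (4-methoxyphenyl)methanol | COc1ccc(CO)cc1 | starting material
3 | 1-{[(2-bromoprop-2-en-1-yl)oxy]methyl}-4-methoxybenzene | C=C(Br)COCc1ccc(OC)cc1 | intermediate
4 | 2-bromoprop-2-en-1-ol | C=C(Br)CO | starting material
5 | 2-bromo-3-[(2-methoxypropan-2-yl)oxy]prop-1-ene | C=C(Br)COC(C)(C)OC | intermediate
6 | 3-methylfuran-2(5H)-one | CC1=CCOC1=O | starting material
7 | sodium (Z)-4-hydroxy-2-methylbut-2-enoate | [Na+].[O-]C(=O)/C(C)=C\CO | intermediate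
8 | (Z)-4-acetoxy-2-methylbut-2-enoic acid | OC(=O)/C(C)=C\COC(C)=O | intermediate
9 | (S)-5-(hydroxymethyl)furan-2(5H)-one | O=C1C=C[C@@H](CO)O1 | starting material
10 | (S)-5-{[(tert-butyldimethylsilyl)oxy]methyl}furan-2(5H)-one | O=C1C=C[C@@H](CO[Si](C)(C)C(C)(C)C)O1 | intermediate
11 | (4R,5S)-5-{[(tert-butyldimethylsilyl)oxy]methyl}-4-{3-[(4-methoxybenzyl)oxy]prop-1-en-2-yl}dihydrofuran-2(3H)-one | O=C1C[C@H](C(=C)COCc2ccc(OC)cc2)[C@@H](CO[Si](C)(C)C(C)(C)C)O1 | intermediate
12 | (3S,4S,5S)-5-{[(tert-butyldimethylsilyl)oxy]methyl}-3-hydroxy-4-{3-[(4-methoxybenzyl)oxy]prop-1-en-2-yl}dihydrofuran-2(3H)-one | O=C1[C@@H](O)[C@H](C(=C)COCc2ccc(OC)cc2)[C@@H](CO[Si](C)(C)C(C)(C)C)O1 | intermediate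
13 | (3S,4R,5S)-3-[(tert-butyldimethylsilyl)oxy]-5-{[(tert-butyldimethylsilyl)oxy]methyl}-4-{3-[(4-methoxybenzyl)oxy]prop-1-en-2-yl}dihydrofuran-2(3H)-one | O=C1[C@@H](O[Si](C)(C)C(C)(C)C)[C@H](C(=C)COCc2ccc(OC)cc2)[C@@H](CO[Si](C)(C)C(C)(C)C)O1 | intermediate
14 | lactol of 13 (tetrahydrofuran-2-ol, anomer mixture) | OC1[C@@H](O[Si](C)(C)C(C)(C)C)[C@H](C(=C)COCc2ccc(OC)cc2)[C@@H](CO[Si](C)(C)C(C)(C)C)O1 | intermediate
15 | ethyl (triphenyl-λ5-phosphanylidene)acetate | CCOC(=O)C=P(c1ccccc1)(c1ccccc1)c1ccccc1 | starting material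
16 | ethyl (E)-4,7-bis[(tert-butyldimethylsilyl)oxy]-6-hydroxy-5-{3-[(4-methoxybenzyl)oxy]prop-1-en-2-yl}hept-2-enoate | CCOC(=O)/C=C/[C@@H](O[Si](C)(C)C(C)(C)C)[C@H](C(=C)COCc1ccc(OC)cc1)[C@H](O)CO[Si](C)(C)C(C)(C)C | intermediate
17 | 6-O-tosylate of 16 | CCOC(=O)/C=C/[C@@H](O[Si](C)(C)C(C)(C)C)[C@H](C(=C)COCc1ccc(OC)cc1)[C@H](OS(=O)(=O)c1ccc(C)cc1)CO[Si](C)(C)C(C)(C)C | intermediate
18 | ethyl trimethylsilyl ketene acetal of 19 (E/Z mixture, not isolated) | CCOC(O[Si](C)(C)C)=C[C@@H](C(=C)COC(C)(C)OC)[C@@H](O[Si](C)(C)C(C)(C)C)[C@H](C(=C)COCc1ccc(OC)cc1)[C@H](OS(=O)(=O)c1ccc(C)cc1)CO[Si](C)(C)C(C)(C)C | intermediate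
19 | ethyl 4,7-bis[(tert-butyldimethylsilyl)oxy]-3-{3-[(2-methoxypropan-2-yl)oxy]prop-1-en-2-yl}-5-{3-[(4-methoxybenzyl)oxy]prop-1-en-2-yl}-6-(tosyloxy)heptanoate | CCOC(=O)C[C@@H](C(=C)COC(C)(C)OC)[C@@H](O[Si](C)(C)C(C)(C)C)[C@H](C(=C)COCc1ccc(OC)cc1)[C@H](OS(=O)(=O)c1ccc(C)cc1)CO[Si](C)(C)C(C)(C)C | intermediate
20 | 2-methyl derivative of 19 (C10 epimers) | CCOC(=O)C(C)[C@@H](C(=C)COC(C)(C)OC)[C@@H](O[Si](C)(C)C(C)(C)C)[C@H](C(=C)COCc1ccc(OC)cc1)[C@H](OS(=O)(=O)c1ccc(C)cc1)CO[Si](C)(C)C(C)(C)C | intermediate
21 | ethyl 4-[(tert-butyldimethylsilyl)oxy]-7-hydroxy-3-(3-hydroxyprop-1-en-2-yl)-5-{3-[(4-methoxybenzyl)oxy]prop-1-en-2-yl}-2-methyl-6-(tosyloxy)heptanoate (not isolated) | CCOC(=O)C(C)[C@@H](C(=C)CO)[C@@H](O[Si](C)(C)C(C)(C)C)[C@H](C(=C)COCc1ccc(OC)cc1)[C@H](OS(=O)(=O)c1ccc(C)cc1)CO | intermediate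
22 | 3-methyl-5-methylideneoxan-2-one with the C6-silyloxy, C7-alkenyl, C8-tosyloxy, C9-hydroxy chain on ring C4 (C10 epimers) | CC1C(=O)OCC(=C)[C@H]1[C@@H](O[Si](C)(C)C(C)(C)C)[C@H](C(=C)COCc2ccc(OC)cc2)[C@H](OS(=O)(=O)c2ccc(C)cc2)CO | intermediate
23 | the same oxan-2-one with a terminal C8–C9 oxirane, C8 inverted (not isolated in the main route) | CC1C(=O)OCC(=C)[C@H]1[C@@H](O[Si](C)(C)C(C)(C)C)[C@H](C(=C)COCc2ccc(OC)cc2)[C@@H]2CO2 | intermediate
24 | cis-fused 5-[(tert-butyldimethylsilyl)oxy]-7-hydroxy-6-{3-[(4-methoxybenzyl)oxy]prop-1-en-2-yl}-8a-methyl-4-methylidene-octahydro-1H-isochromen-1-one | C[C@@]12C[C@H](O)[C@@H](C(=C)COCc3ccc(OC)cc3)[C@H](O[Si](C)(C)C(C)(C)C)[C@@H]1C(=C)COC2=O | intermediate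
25 | lactol of 24 (anomer mixture) | C[C@@]12C[C@H](O)[C@@H](C(=C)COCc3ccc(OC)cc3)[C@H](O[Si](C)(C)C(C)(C)C)[C@@H]1C(=C)COC2O | intermediate
26 | 6-O-TBS-12-O-(4-methoxybenzyl)-elematriene-8,15-diol | C=C[C@]1(C)C[C@H](O)[C@@H](C(=C)COCc2ccc(OC)cc2)[C@H](O[Si](C)(C)C(C)(C)C)[C@@H]1C(=C)CO | intermediate
27 | 15-O-TBS ether of 26 | C=C[C@]1(C)C[C@H](O)[C@@H](C(=C)COCc2ccc(OC)cc2)[C@H](O[Si](C)(C)C(C)(C)C)[C@@H]1C(=C)CO[Si](C)(C)C(C)(C)C | intermediate
28 | (Z)-4-acetoxy-2-methylbut-2-enoic 2,4,6-trichlorobenzoic anhydride (not isolated) | O=C(OC(=O)/C(C)=C\COC(C)=O)c1c(Cl)cc(Cl)cc1Cl | intermediate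
29 | 8-O-[(Z)-4-acetoxy-2-methylbut-2-enoyl] ester of 27 | C=C[C@]1(C)C[C@H](OC(=O)/C(C)=C\COC(C)=O)[C@@H](C(=C)COCc2ccc(OC)cc2)[C@H](O[Si](C)(C)C(C)(C)C)[C@@H]1C(=C)CO[Si](C)(C)C(C)(C)C | intermediate
30 | 12-alcohol (6,15-bis-O-TBS) | C=C[C@]1(C)C[C@H](OC(=O)/C(C)=C\COC(C)=O)[C@@H](C(=C)CO)[C@H](O[Si](C)(C)C(C)(C)C)[C@@H]1C(=C)CO[Si](C)(C)C(C)(C)C | intermediate
31 | 12-al (6,15-bis-O-TBS) | C=C[C@]1(C)C[C@H](OC(=O)/C(C)=C\COC(C)=O)[C@@H](C(=C)C=O)[C@H](O[Si](C)(C)C(C)(C)C)[C@@H]1C(=C)CO[Si](C)(C)C(C)(C)C | intermediate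
32 | 6,15-dihydroxy-12-al | C=C[C@]1(C)C[C@H](OC(=O)/C(C)=C\COC(C)=O)[C@@H](C(=C)C=O)[C@H](O)[C@@H]1C(=C)CO | intermediate
33 | target acid | C=C[C@]1(C)C[C@H](OC(=O)/C(C)=C\COC(C)=O)[C@@H](C(=C)C(=O)O)[C@H](O)[C@@H]1C(=C)CO | target

**Step count and risks**

Total steps: 23. Longest linear sequence: 19 steps (steps 5–23, from 9).

Steps most likely to fail:

(a) Step 15. Attack of the hindered, fully substituted lactone enolate on the epoxide may be slow, so that 5-exo opening at C8, base-induced isomerisation of the epoxide or elimination of the tosylate compete with ring closure. The fallback replaces the epoxide opening by a direct 6-exo-tet alkylation with a primary iodide. It sets out from 22: NaH (1.0 equiv, THF, 0 °C) gives the epoxy lactone 23, which is isolated. LiI/AcOH in THF opens it at the primary carbon to the iodohydrin F1. TESOTf/2,6-lutidine gives the triethylsilyl ether F2. LiN(SiMe3)2 in THF/DMPU (−78 → 0 °C) closes the ring under the same cis-fusion control to the bicyclic silyl ether F3. PPTS in MeOH removes the triethylsilyl group selectively and the route is rejoined at 24.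

(b) Step 12. The cuprate may add slowly to the hindered γ-silyloxy enoate, the anti facial preference may erode with the bulky silyl ether, or the reagent may attack the tosylate. The fallback replaces substrate control by catalyst control. It sets out from 17 and 5: halogen–lithium exchange of 5 (t-BuLi, Et2O, −78 °C) and quenching with 2-isopropoxy-4,4,5,5-tetramethyl-1,3,2-dioxaborolane gives the alkenylboronate F4. F4 is added to 17 with [Rh(cod)OH]2 and the BINAP enantiomer matched to the anti adduct (dioxane/H2O, 50 °C, monovalent rhodium conjugate addition). This returns the route at 19.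

(c) Step 19. The Z double bond of the activated acid may isomerise to the E (tiglate-type) isomer through reversible conjugate addition of DMAP or Et3N, or the alcohol may be acylated at the trichlorobenzoyl carbonyl. The fallback builds the double bond on the substrate. It sets out from 27: DCC/DMAP esterification with 2-[bis(2,2,2-trifluoroethoxy)phosphoryl]propanoic acid gives the phosphonate ester F5. Still–Gennari olefination of F5 with 2-oxoethyl acetate (KN(SiMe3)2, 18-crown-6, THF, −78 °C) should give the Z-trisubstituted enoate and returns the route at 29.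

Further compounds
F1 | step 15 | 3-methyl-5-methylideneoxan-2-one with C8-hydroxy C9-iodo chain (iodohydrin, C8 configured as in 23) | CC1C(=O)OCC(=C)[C@H]1[C@@H](O[Si](C)(C)C(C)(C)C)[C@H](C(=C)COCc2ccc(OC)cc2)[C@@H](O)CI
F2 | step 15 | 8-O-triethylsilyl ether of F1 | CC1C(=O)OCC(=C)[C@H]1[C@@H](O[Si](C)(C)C(C)(C)C)[C@H](C(=C)COCc2ccc(OC)cc2)[C@@H](O[Si](CC)(CC)CC)CI
F3 | step 15 | 7-O-triethylsilyl ether of 24 (cis-fused bicyclic lactone) | C[C@@]12C[C@H](O[Si](CC)(CC)CC)[C@@H](C(=C)COCc3ccc(OC)cc3)[C@H](O[Si](C)(C)C(C)(C)C)[C@@H]1C(=C)COC2=O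
F4 | step 12 | 2-{3-[(2-methoxypropan-2-yl)oxy]prop-1-en-2-yl}-4,4,5,5-tetramethyl-1,3,2-dioxaborolane | C=C(COC(C)(C)OC)B1OC(C)(C)C(C)(C)O1
F5 | step 19 | 8-O-{2-[bis(2,2,2-trifluoroethoxy)phosphoryl]propanoyl} ester of 27 (epimers at the phosphonate carbon) | C=C[C@]1(C)C[C@H](OC(=O)C(C)P(=O)(OCC(F)(F)F)OCC(F)(F)F)[C@@H](C(=C)COCc2ccc(OC)cc2)[C@H](O[Si](C)(C)C(C)(C)C)[C@@H]1C(=C)CO[Si](C)(C)C(C)(C)C
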